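**Retrosynthetic overview**

1. The carbocycle and the lactone are made last and together. An intramolecular Cr(II) allylation of the Z-enal / 2-(bromomethyl)enoate 20 forms C6–C7 and the ten-membered ring, and O6–C12 lactonisation follows. The acrylate unit comes from the C7 aldehyde and methyl propiolate.
2. The 3(2H)-furanone ring (O, C10, C1, C2, C3) is not closed as a five-membered ring. It grows out of the oxirane O–C10–C1 of an anomeric alkynyl epoxide by insertion of the alkyne carbons C2 and C3 (one-pot epoxidation / gold-catalysed ring expansion). The same step sets C10 and brings in the C8 ester with inversion.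
3. Enabling feature: the C1 ketone is α to the oxygenated quaternary C10 and 1,4 to the C8 oxygen. O(C8) and C1 can therefore be tied as a temporary 4,5-dihydrofuran. Its enol ether C1=C10 takes up the new ring oxygen, and its O–C8 bond is the leaving group for the acyloxy group.
4. The key-step precursor 8 comes from a Pd coupling (C1–C2) of the ketene acetal phosphate of the L-glutamic-acid-derived lactone 1 (C1, C7–C10) with the commercial (Z)-enynol 5 (C2–C6, C15, Z-C4=C5).
5. Order of rings: temporary dihydrofuran (from 1) → oxirane → furanone (temporary ring opened) → carbocycle and γ-lactone.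

Key step: step 6

Remark: atoms are numbered as in germacranolides (furanone = O, C10, C1, C2, C3; lactone on C6/C7; ester on C8). It is assumed that DMDO attacks the enol ether of 8 anti to the CH2OTBDPS group, as electrophiles do with the enolate of the parent lactone; DMDO is used as a pre-made acetone solution.

**Route**

Step 1
Reactants: 1 (S)-5-(hydroxymethyl)dihydrofuran-2(3H)-one
Product: 2 (S)-5-[(tert-butyldiphenylsilyloxy)methyl]dihydrofuran-2(3H)-one
Conditions: TBDPSCl, imidazole, DMF, 0 °C → rt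
Reagents that add atoms: tert-butyl(chloro)diphenylsilane, CC(C)(C)[Si](Cl)(c1ccccc1)c1ccccc1
Why: Silyl ether formation at the primary alcohol; the bulky TBDPS group later shields one face of the five-membered ring.

Step 2
Reactants: 2 (S)-5-[(tert-butyldiphenylsilyloxy)methyl]dihydrofuran-2(3H)-one
Product: 3 (5S)-5-[(tert-butyldiphenylsilyloxy)methyl]-3-methyldihydrofuran-2(3H)-one (both C3 epimers)
Conditions: LDA, THF, −78 °C; MeI, −78 → −40 °C
Reagents that add atoms: iodomethane, CI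
Why: Lactone enolate alkylation introduces C14; the configuration of the methylated carbon (C10) does not matter because it becomes sp2 in step 3.

Step 3
Reactants: 3 (5S)-5-[(tert-butyldiphenylsilyloxy)methyl]-3-methyldihydrofuran-2(3H)-one
Product: 4 (S)-5-[(tert-butyldiphenylsilyloxy)methyl]-3-methyl-4,5-dihydrofuran-2-yl diphenyl phosphate
Conditions: KHMDS, HMPA, THF, −78 °C; (PhO)2P(O)Cl
Reagents that add atoms: diphenyl chlorophosphate, O=P(Cl)(Oc1ccccc1)Oc1ccccc1
Why: O-Phosphorylation of the potassium lactone enolate gives the cyclic ketene acetal phosphate, an established cross-coupling handle for lactone carbonyls.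

Step 4
Reactants: 5 (Z)-3-methylpent-2-en-4-yn-1-ol
Product: 6 (Z)-5-(4-methoxybenzyloxy)-3-methylpent-3-en-1-yne
Conditions: NaH, PMBCl, Bu4NI (cat.), THF, 0 °C → rt
Reagents that add atoms: 4-methoxybenzyl chloride, COc1ccc(CCl)cc1
Why: Williamson ether synthesis on the alkoxide; the Z-alkene and the terminal alkyne are not touched.

Step 5
Reactants: 6 (Z)-5-(4-methoxybenzyloxy)-3-methylpent-3-en-1-yne; 4 (S)-5-[(tert-butyldiphenylsilyloxy)methyl]-3-methyl-4,5-dihydrofuran-2-yl diphenyl phosphate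
Product: 8 tert-butyl({(2S)-5-[(Z)-5-(4-methoxybenzyloxy)-3-methylpent-3-en-1-yn-1-yl]-4-methyl-2,3-dihydrofuran-2-yl}methoxy)diphenylsilane, via alkynylzinc chloride 7 (not isolated)
Conditions: 6, n-BuLi, THF, −78 °C, then ZnCl2, → 0 °C; then 4, Pd(PPh3)4 (5 mol %), THF, rt → 40 °C
Reagents that add atoms: none
Why: Negishi coupling; Pd(0) inserts into the C–O bond of the ketene acetal phosphate and the alkynylzinc delivers the Z-enyne, which forms C1–C2 and the temporary 2-alkynyl-4,5-dihydrofuran.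

Step 6
Reactants: 8 tert-butyl({(2S)-5-[(Z)-5-(4-methoxybenzyloxy)-3-methylpent-3-en-1-yn-1-yl]-4-methyl-2,3-dihydrofuran-2-yl}methoxy)diphenylsilane; 9 (S)-2-methylbutanoic acid
Product: 12 (R)-1-(tert-butyldiphenylsilyloxy)-3-{(R)-5-[(Z)-4-(4-methoxybenzyloxy)but-2-en-2-yl]-2-methyl-3-oxo-2,3-dihydrofuran-2-yl}propan-2-yl (S)-2-methylbutanoate, via anomeric alkynyl epoxide 10 (not isolated), via bicyclic alkoxyfurylium carboxylate 11 (not isolated)
Conditions: DMDO (1.1 equiv, acetone), CH2Cl2, −78 → −40 °C; volatiles removed cold; then 9 (3 equiv), Ph3PAuNTf2 (5 mol %), 4 Å MS, toluene, −20 → 50 °C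
Reagents that add atoms: dimethyldioxirane, CC1(C)OO1
Why: Proposed new method: DMDO epoxidises the electron-rich tetrasubstituted enol ether C1=C10 of 8 anti to the C8 CH2OTBDPS group (the 1,3-induction that makes reactions of the parent lactone enolate trans-selective), which sets C10 as R and gives the anomeric oxirane 10 (O, C10, C1). Acid and the π-acidic gold catalyst then ionise the anomeric C1–O bond of the oxirane (assisted by the ring oxygen on C8), and the freed C10 oxygen adds 5-endo-dig to C3 of the gold-activated alkyne; protodeauration leaves the bicyclic 3-alkoxyfurylium carboxylate 11, so the three-membered ring has been expanded by C2 and C3 into the five-membered furanone ring. The carboxylate of 9 then attacks C8 of 11 in an SN2 reaction (inversion, S to R), which cleaves the temporary O–C8 bond, turns that oxygen into the C1 carbonyl oxygen and installs the ester. Closest known reaction types: the gold-catalysed ring expansion of alkynyl oxiranes to furans, the gold-catalysed 5-endo-dig cyclisation of α′-oxygenated ynones and their hemiketals to 3(2H)-furanones, the opening of glycal epoxides at the anomeric carbon, and the inverting opening of cyclic acyloxonium ions by carboxylates (Prévost type). The step needs chemoselective epoxidation (the enol ether is by far the most nucleophilic alkene, so the enyne alkene and the PMB ether should not react at −78 °C) and carboxylate attack at C8 instead of hydrolysis at C1 (strictly anhydrous conditions; additions at C1 and C3 are reversible, and C10 is tertiary and cannot react by SN2).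

Step 7
Reactants: 12 (R)-1-(tert-butyldiphenylsilyloxy)-3-{(R)-5-[(Z)-4-(4-methoxybenzyloxy)but-2-en-2-yl]-2-methyl-3-oxo-2,3-dihydrofuran-2-yl}propan-2-yl (S)-2-methylbutanoate
Product: 13 (R)-1-hydroxy-3-{(R)-5-[(Z)-4-(4-methoxybenzyloxy)but-2-en-2-yl]-2-methyl-3-oxo-2,3-dihydrofuran-2-yl}propan-2-yl (S)-2-methylbutanoate
Conditions: HF·pyridine, pyridine, THF, 0 °C → rt
Reagents that add atoms: none
Why: Fluoride-mediated silyl ether cleavage under pyridine-buffered, non-basic conditions that should suppress 1,2-acyl migration to the freed primary hydroxyl.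

Step 8
Reactants: 13 (R)-1-hydroxy-3-{(R)-5-[(Z)-4-(4-methoxybenzyloxy)but-2-en-2-yl]-2-methyl-3-oxo-2,3-dihydrofuran-2-yl}propan-2-yl (S)-2-methylbutanoate
Product: 14 (R)-1-oxo-3-{(R)-5-[(Z)-4-(4-methoxybenzyloxy)but-2-en-2-yl]-2-methyl-3-oxo-2,3-dihydrofuran-2-yl}propan-2-yl (S)-2-methylbutanoate
Conditions: Dess–Martin periodinane, CH2Cl2, 0 °C → rt; used crude
Reagents that add atoms: none
Why: Dess–Martin oxidation gives the α-acyloxy aldehyde under neutral conditions that should not epimerise C8.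

Step 9
Reactants: 14 (R)-1-oxo-3-{(R)-5-[(Z)-4-(4-methoxybenzyloxy)but-2-en-2-yl]-2-methyl-3-oxo-2,3-dihydrofuran-2-yl}propan-2-yl (S)-2-methylbutanoate; 15 methyl propiolate
Product: 17 methyl (4R)-3-hydroxy-5-{(R)-5-[(Z)-4-(4-methoxybenzyloxy)but-2-en-2-yl]-2-methyl-3-oxo-2,3-dihydrofuran-2-yl}-2-methylidene-4-{[(S)-2-methylbutanoyl]oxy}pentanoate (both C3 epimers), via α-aluminated acrylate 16 (not isolated)
Conditions: 15, DIBAL-H, NMO, THF, 0 °C; then 14, 0 °C → rt
Reagents that add atoms: none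
Why: Vinylalumination (hydroalumination of the propiolate and 1,2-addition of the α-aluminated acrylate to the aldehyde) gives the Morita–Baylis–Hillman-type adduct without amine base; the new carbinol centre (C7) is lost in step 10.

Step 10
Reactants: 17 methyl (4R)-3-hydroxy-5-{(R)-5-[(Z)-4-(4-methoxybenzyloxy)but-2-en-2-yl]-2-methyl-3-oxo-2,3-dihydrofuran-2-yl}-2-methylidene-4-{[(S)-2-methylbutanoyl]oxy}pentanoate
Product: 18 methyl (2Z,4R)-2-(bromomethyl)-5-{(R)-5-[(Z)-4-(4-methoxybenzyloxy)but-2-en-2-yl]-2-methyl-3-oxo-2,3-dihydrofuran-2-yl}-4-{[(S)-2-methylbutanoyl]oxy}pent-2-enoate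
Conditions: PBr3, Et2O, −10 → 0 °C
Reagents that add atoms: phosphorus tribromide, BrP(Br)Br
Why: SN2′ bromination of the Morita–Baylis–Hillman alcohol transposes the alkene and gives the (Z)-2-(bromomethyl)enoate.

Step 11
Reactants: 18 methyl (2Z,4R)-2-(bromomethyl)-5-{(R)-5-[(Z)-4-(4-methoxybenzyloxy)but-2-en-2-yl]-2-methyl-3-oxo-2,3-dihydrofuran-2-yl}-4-{[(S)-2-methylbutanoyl]oxy}pent-2-enoate
Product: 19 methyl (2Z,4R)-2-(bromomethyl)-5-{(R)-5-[(Z)-4-hydroxybut-2-en-2-yl]-2-methyl-3-oxo-2,3-dihydrofuran-2-yl}-4-{[(S)-2-methylbutanoyl]oxy}pent-2-enoate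
Conditions: DDQ, CH2Cl2/pH 7 buffer (10:1), 0 °C
Reagents that add atoms: none
Why: Oxidative PMB ether cleavage (hydride abstraction by DDQ, then hydrolysis) should leave the allylic bromide and both esters intact.

Step 12
Reactants: 19 methyl (2Z,4R)-2-(bromomethyl)-5-{(R)-5-[(Z)-4-hydroxybut-2-en-2-yl]-2-methyl-3-oxo-2,3-dihydrofuran-2-yl}-4-{[(S)-2-methylbutanoyl]oxy}pent-2-enoate
Product: 20 methyl (2Z,4R)-2-(bromomethyl)-5-{(R)-2-methyl-3-oxo-5-[(Z)-4-oxobut-2-en-2-yl]-2,3-dihydrofuran-2-yl}-4-{[(S)-2-methylbutanoyl]oxy}pent-2-enoate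
Conditions: MnO2, CH2Cl2, rt
Reagents that add atoms: none
Why: MnO2 oxidises only the allylic alcohol and should keep the Z geometry of the trisubstituted alkene.

Step 13
Reactants: 20 methyl (2Z,4R)-2-(bromomethyl)-5-{(R)-2-methyl-3-oxo-5-[(Z)-4-oxobut-2-en-2-yl]-2,3-dihydrofuran-2-yl}-4-{[(S)-2-methylbutanoyl]oxy}pent-2-enoate
Product: 22 target CNP0174601.1 with (6R,7R,8R,10R) configuration and the (S)-2-methylbutanoate on O8, via macrocyclic hydroxy ester 21 (not isolated)
Conditions: CrCl2 (10 equiv), THF/DMF, rt, slow addition (about 2 mM); then p-TsOH (cat.), CH2Cl2, rt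
Reagents that add atoms: none
Why: Intramolecular Nozaki–Hiyama-type (Barbier) allylation: the allylchromium(III) species adds to the Z-enal through a chair-like transition state that should give the anti (6,7-trans) adduct, the facial sense relative to C8 being left to the strain-minimised macrocyclic transition state, and acid then closes the α-methylene γ-lactone.

**Compound list**

1 | (S)-5-(hydroxymethyl)dihydrofuran-2(3H)-one | O=C1CC[C@@H](CO)O1 | starting material
2 | (S)-5-[(tert-butyldiphenylsilyloxy)methyl]dihydrofuran-2(3H)-one | O=C1CC[C@@H](CO[Si](c2ccccc2)(c2ccccc2)C(C)(C)C)O1 | intermediate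
3 | (5S)-5-[(tert-butyldiphenylsilyloxy)methyl]-3-methyldihydrofuran-2(3H)-one (both C3 epimers) | CC1C[C@@H](CO[Si](c2ccccc2)(c2ccccc2)C(C)(C)C)OC1=O | intermediate
4 | (S)-5-[(tert-butyldiphenylsilyloxy)methyl]-3-methyl-4,5-dihydrofuran-2-yl diphenyl phosphate | CC1=C(OP(=O)(Oc2ccccc2)Oc2ccccc2)O[C@H](CO[Si](c2ccccc2)(c2ccccc2)C(C)(C)C)C1 | intermediate
5 | (Z)-3-methylpent-2-en-4-yn-1-ol | C#C/C(C)=C\CO | starting material
6 | (Z)-5-(4-methoxybenzyloxy)-3-methylpent-3-en-1-yne | C#C/C(C)=C\COCc1ccc(OC)cc1 | intermediate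
7 | chloro[(Z)-5-(4-methoxybenzyloxy)-3-methylpent-3-en-1-yn-1-yl]zinc | Cl[Zn]C#C/C(C)=C\COCc1ccc(OC)cc1 | intermediate
8 | tert-butyl({(2S)-5-[(Z)-5-(4-methoxybenzyloxy)-3-methylpent-3-en-1-yn-1-yl]-4-methyl-2,3-dihydrofuran-2-yl}methoxy)diphenylsilane | CC1=C(C#C/C(C)=C\COCc2ccc(OC)cc2)O[C@H](CO[Si](c2ccccc2)(c2ccccc2)C(C)(C)C)C1 | intermediate
9 | (S)-2-methylbutanoic acid | CC[C@H](C)C(=O)O | starting material
10 | tert-butyl({(1R,3S,5R)-1-[(Z)-5-(4-methoxybenzyloxy)-3-methylpent-3-en-1-yn-1-yl]-5-methyl-2,6-dioxabicyclo[3.1.0]hexan-3-yl}methoxy)diphenylsilane (epoxide oxygen anti to CH2OTBDPS) | C[C@]12O[C@@]1(C#C/C(C)=C\COCc1ccc(OC)cc1)O[C@H](CO[Si](c1ccccc1)(c1ccccc1)C(C)(C)C)C2 | intermediate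
11 | (2S,3aR)-2-[(tert-butyldiphenylsilyloxy)methyl]-5-[(Z)-4-(4-methoxybenzyloxy)but-2-en-2-yl]-3a-methyl-3,3a-dihydro-2H-furo[3,2-b]furan-1-ium (S)-2-methylbutanoate | C[C@@]12C[C@@H](CO[Si](c3ccccc3)(c3ccccc3)C(C)(C)C)[O+]=C1C=C(/C(C)=C\COCc1ccc(OC)cc1)O2.CC[C@H](C)C(=O)[O-] | intermediate
12 | (R)-1-(tert-butyldiphenylsilyloxy)-3-{(R)-5-[(Z)-4-(4-methoxybenzyloxy)but-2-en-2-yl]-2-methyl-3-oxo-2,3-dihydrofuran-2-yl}propan-2-yl (S)-2-methylbutanoate | C/C(=C/COCc1ccc(OC)cc1)C1=CC(=O)[C@@](C)(C[C@@H](OC(=O)[C@@H](C)CC)CO[Si](c2ccccc2)(c2ccccc2)C(C)(C)C)O1 | intermediate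
13 | (R)-1-hydroxy-3-{(R)-5-[(Z)-4-(4-methoxybenzyloxy)but-2-en-2-yl]-2-methyl-3-oxo-2,3-dihydrofuran-2-yl}propan-2-yl (S)-2-methylbutanoate | C/C(=C/COCc1ccc(OC)cc1)C1=CC(=O)[C@@](C)(C[C@@H](OC(=O)[C@@H](C)CC)CO)O1 | intermediate
14 | (R)-1-oxo-3-{(R)-5-[(Z)-4-(4-methoxybenzyloxy)but-2-en-2-yl]-2-methyl-3-oxo-2,3-dihydrofuran-2-yl}propan-2-yl (S)-2-methylbutanoate | C/C(=C/COCc1ccc(OC)cc1)C1=CC(=O)[C@@](C)(C[C@@H](OC(=O)[C@@H](C)CC)C=O)O1 | intermediate
15 | methyl propiolate | C#CC(=O)OC | starting material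
16 | methyl 2-(diisobutylalumanyl)prop-2-enoate | C=C(C(=O)OC)[Al](CC(C)C)CC(C)C | intermediate
17 | methyl (4R)-3-hydroxy-5-{(R)-5-[(Z)-4-(4-methoxybenzyloxy)but-2-en-2-yl]-2-methyl-3-oxo-2,3-dihydrofuran-2-yl}-2-methylidene-4-{[(S)-2-methylbutanoyl]oxy}pentanoate (both C3 epimers) | C/C(=C/COCc1ccc(OC)cc1)C1=CC(=O)[C@@](C)(C[C@@H](OC(=O)[C@@H](C)CC)C(O)C(=C)C(=O)OC)O1 | intermediate
18 | methyl (2Z,4R)-2-(bromomethyl)-5-{(R)-5-[(Z)-4-(4-methoxybenzyloxy)but-2-en-2-yl]-2-methyl-3-oxo-2,3-dihydrofuran-2-yl}-4-{[(S)-2-methylbutanoyl]oxy}pent-2-enoate | C/C(=C/COCc1ccc(OC)cc1)C1=CC(=O)[C@@](C)(C[C@@H](OC(=O)[C@@H](C)CC)/C=C(\CBr)C(=O)OC)O1 | intermediate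
19 | methyl (2Z,4R)-2-(bromomethyl)-5-{(R)-5-[(Z)-4-hydroxybut-2-en-2-yl]-2-methyl-3-oxo-2,3-dihydrofuran-2-yl}-4-{[(S)-2-methylbutanoyl]oxy}pent-2-enoate | C/C(=C/CO)C1=CC(=O)[C@@](C)(C[C@@H](OC(=O)[C@@H](C)CC)/C=C(\CBr)C(=O)OC)O1 | intermediate
20 | methyl (2Z,4R)-2-(bromomethyl)-5-{(R)-2-methyl-3-oxo-5-[(Z)-4-oxobut-2-en-2-yl]-2,3-dihydrofuran-2-yl}-4-{[(S)-2-methylbutanoyl]oxy}pent-2-enoate | C/C(=C/C=O)C1=CC(=O)[C@@](C)(C[C@@H](OC(=O)[C@@H](C)CC)/C=C(\CBr)C(=O)OC)O1 | intermediate
21 | macrocyclic hydroxy ester: ten-membered carbocycle closed, free C6 hydroxyl, C12 methyl ester, configuration at C6/C7/C8/C10 as in 22 | COC(=O)C(=C)[C@H]1[C@H](O)/C=C(/C)C2=CC(=O)[C@@](C)(C[C@H]1OC(=O)[C@@H](C)CC)O2 | intermediate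
22 | CNP0174601.1, (6R,7R,8R,10R)-furanoheliangolide 8-O-[(S)-2-methylbutanoate], 4Z | C=C1C(=O)O[C@@H]2/C=C(/C)C3=CC(=O)[C@@](C)(C[C@@H](OC(=O)[C@@H](C)CC)[C@@H]12)O3 | target

**Summary**

Total step count: 13. Longest linear sequence: 12 steps (from 1 through steps 1–3 and 5–13; step 4 is the side branch).

Steps most likely to fail:

1. Step 6 (proposed new method). Three processes could spoil it:
   - poor facial selectivity in the epoxidation, which would scramble C10;
   - 1,2-acyl migration or hydrolysis of the anomeric ester before the gold-catalysed cyclisation;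
   - elimination instead of SN2 entry of the carboxylate at the hindered C8.

   Fallback with known chemistry, from 3 back to 12: the potassium enolate of 3 is hydroxylated with the Davis oxaziridine trans to the C8 substituent to give (3R,5S)-3-hydroxy-3-methyl lactone F1. Addition of the lithium acetylide of 6 (2.2 equiv) to the lactone gives dihydroxy ynone F2. Mitsunobu esterification of its secondary C8 hydroxyl with 9 (preformed PPh3–DIAD betaine, inversion) gives ester ynone F3. Gold(I)-catalysed 5-endo-dig cyclisation of this α′-hydroxy ynone gives 12.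

2. Step 13. The risks are 1,4-elimination of the C8 acyloxy group from the allylchromium species, attack on the wrong face relative to C8, and intermolecular coupling in competition with ring closure.

3. Step 5. The risks are hydrolysis or ring opening of the sensitive five-membered ketene acetal phosphate and slow oxidative addition at the tetrasubstituted enol phosphate.

   Fallback, from 3 and 6 back to 8: addition of the lithium acetylide of 6 to lactone 3 (BF3·OEt2, THF, −78 °C) gives γ-hydroxy ynone F4 (in equilibrium with its lactol). Dehydration through the lactol (MsCl, Et3N, CH2Cl2, 0 °C) gives the cyclic enol ether 8.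

Further compounds
F1 | step 6 | (3R,5S)-5-[(tert-butyldiphenylsilyloxy)methyl]-3-hydroxy-3-methyldihydrofuran-2(3H)-one | C[C@@]1(O)C[C@@H](CO[Si](c2ccccc2)(c2ccccc2)C(C)(C)C)OC1=O
F2 | step 6 | (4R,6S,Z)-dihydroxy ynone: 7-(tert-butyldiphenylsilyloxy)-4,6-dihydroxy-1-[(Z)-4-(4-methoxybenzyloxy)but-2-en-2-yl]-4-methylhept-1-yn-3-one | C/C(=C/COCc1ccc(OC)cc1)C#CC(=O)[C@](C)(O)C[C@H](O)CO[Si](c1ccccc1)(c1ccccc1)C(C)(C)C
F3 | step 6 | C8-inverted (S)-2-methylbutanoate of F2 (8R, free tertiary C10 hydroxyl, ynone) | C/C(=C/COCc1ccc(OC)cc1)C#CC(=O)[C@](C)(O)C[C@@H](OC(=O)[C@@H](C)CC)CO[Si](c1ccccc1)(c1ccccc1)C(C)(C)C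
F4 | step 5 | (6S)-7-(tert-butyldiphenylsilyloxy)-6-hydroxy-1-[(Z)-4-(4-methoxybenzyloxy)but-2-en-2-yl]-4-methylhept-1-yn-3-one (both C4 epimers) | C/C(=C/COCc1ccc(OC)cc1)C#CC(=O)C(C)C[C@H](O)CO[Si](c1ccccc1)(c1ccccc1)C(C)(C)C
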